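The benzene ring of the isochromanone (C4a, C5–C8, C8a) is assembled last, from an open-chain diazo ketone and methoxyethyne. The feature exploited is its substitution pattern: a free hydroxyl at C8 beside the lactone-bearing C8a and a methyl ether at C6, meta to it, which is what a vinylketene–alkoxyalkyne benzannulation delivers. One photochemical–thermal operation (Wolff shift, [2+2], 4π opening, 6π closure) forms C4a–C5, C5–C6, C7–C8 and C8–C8a on an intact (R)-δ-lactone. The precursor is the (6R)-4-(diazoacetyl)-5,6-dihydropyran-2-one carrying the (6S)-silyloxyundecyl chain, made from (S)-oct-1-yn-3-ol by chain extension, asymmetric vinylogous aldol, lactonisation, triflation, Stille acetylation and diazo transfer.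

Key step: step 11

Remark: compounds 1, 3, 8, 13 and 18 are taken as purchased; 20 is low-boiling and is made just before use; C1–C8a are isochromanone locants, C1′–C11′ side-chain locants, and the target is (3R,6′S).

Step 1
Reactants: 1 (S)-oct-1-yn-3-ol
Product: 2 (S)-tert-butyldimethyl(oct-1-yn-3-yloxy)silane
Conditions: TBSCl, imidazole, DMF, rt
Reagents that add atoms: tert-butyldimethylsilyl chloride, CC(C)(C)[Si](C)(C)Cl
Why: Routine silylation of a secondary alcohol, which does not touch the carbinol carbon, so the (S) configuration (the future C6′) is carried over unchanged.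

Step 2
Reactants: 2 (S)-tert-butyldimethyl(oct-1-yn-3-yloxy)silane; 3 4-chloro-1,1-dimethoxybutane
Product: 5 (7S)-7-(tert-butyldimethylsilyloxy)-1,1-dimethoxydodec-5-yne, via lithium acetylide 4 (not isolated)
Conditions: n-BuLi, THF, −78 → 0 °C; then 3, NaI (0.2 equiv), DMPU, 60 °C
Reagents that add atoms: none
Why: Acetylide alkylation (SN2) of a primary halide, with catalytic iodide converting the chloride in situ into the more reactive iodide (Finkelstein exchange); this should join C4′ to C3′ without affecting the silyl ether or the acetal.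

Step 3
Reactants: 5 (7S)-7-(tert-butyldimethylsilyloxy)-1,1-dimethoxydodec-5-yne
Product: 6 (7S)-7-(tert-butyldimethylsilyloxy)-1,1-dimethoxydodecane
Conditions: H2 (1 atm), Pd/C, NaHCO3, EtOAc, rt
Reagents that add atoms: none
Why: Heterogeneous catalytic hydrogenation saturates the alkyne, and the slightly basic medium should protect the acetal and suppress hydrogenolysis of the propargylic C–O bond, so the (S) centre is kept.

Step 4
Reactants: 6 (7S)-7-(tert-butyldimethylsilyloxy)-1,1-dimethoxydodecane
Product: 7 (7S)-7-(tert-butyldimethylsilyloxy)dodecanal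
Conditions: PPTS, acetone/H2O (9:1), 45 °C
Reagents that add atoms: water, O
Why: Mild acid-catalysed hydrolysis of an acyclic dimethyl acetal, which is far more labile than a secondary tert-butyldimethylsilyl ether, should release the aldehyde selectively.

Step 5
Reactants: 7 (7S)-7-(tert-butyldimethylsilyloxy)dodecanal; 8 1-methoxy-1,3-bis(trimethylsilyloxy)buta-1,3-diene (Chan's diene)
Product: 10 methyl (5R,11S)-11-(tert-butyldimethylsilyloxy)-5-hydroxy-3-oxohexadecanoate, via bis-silyl aldol adduct 9 (not isolated)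
Conditions: Ti(OiPr)4 (8 mol%), (S)-BINOL (8 mol%), 4 Å MS, THF, −78 °C → rt; then 1 M HCl, THF, 0 °C
Reagents that add atoms: none
Why: Catalytic asymmetric vinylogous Mukaiyama aldol in which the titanium–(S)-BINOL complex binds the aldehyde and should deliver the γ-carbon of the dienolate to its Si face, setting C5 as (R) (the future C3), after which dilute acid removes both trimethylsilyl groups.

Step 6
Reactants: 10 methyl (5R,11S)-11-(tert-butyldimethylsilyloxy)-5-hydroxy-3-oxohexadecanoate
Product: 11 (6R)-6-[(6S)-6-(tert-butyldimethylsilyloxy)undecyl]oxane-2,4-dione (keto form of the 4-hydroxy-5,6-dihydro-2H-pyran-2-one)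
Conditions: K2CO3, MeOH, rt; then 1 M HCl to pH 3, 0 °C
Reagents that add atoms: none
Why: Base-mediated lactonisation (intramolecular transesterification) of a δ-hydroxy β-keto ester, driven by formation of the stabilised enolate of the product, which leaves the C–O stereocentre untouched.

Step 7
Reactants: 11 (6R)-6-[(6S)-6-(tert-butyldimethylsilyloxy)undecyl]oxane-2,4-dione
Product: 12 (6R)-6-[(6S)-6-(tert-butyldimethylsilyloxy)undecyl]-4-(trifluoromethanesulfonyloxy)-5,6-dihydro-2H-pyran-2-one
Conditions: Tf2O, Et3N, CH2Cl2, −78 °C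
Reagents that add atoms: trifluoromethanesulfonic anhydride, O=S(=O)(OS(=O)(=O)C(F)(F)F)C(F)(F)F
Why: Enol triflate formation, in which the enolised cyclic 1,3-dicarbonyl is sulfonylated at the C4 oxygen to give the triflate conjugated with the lactone carbonyl.

Step 8
Reactants: 12 (6R)-6-[(6S)-6-(tert-butyldimethylsilyloxy)undecyl]-4-(trifluoromethanesulfonyloxy)-5,6-dihydro-2H-pyran-2-one; 13 tributyl(1-ethoxyvinyl)stannane
Product: 15 (6R)-4-acetyl-6-[(6S)-6-(tert-butyldimethylsilyloxy)undecyl]-5,6-dihydro-2H-pyran-2-one, via ethoxyvinyl lactone 14 (not isolated)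
Conditions: Pd(PPh3)4 (5 mol%), LiCl, THF, 60 °C; then 1 M HCl, THF, 0 °C
Reagents that add atoms: water, O
Why: Stille coupling in which zerovalent palladium inserts into the electron-poor vinyl C–OTf bond and the 1-ethoxyvinyl group is transferred from tin under neutral conditions, after which brief acid hydrolysis of the enol ether should unmask the acetyl group.

Step 9
Reactants: 15 (6R)-4-acetyl-6-[(6S)-6-(tert-butyldimethylsilyloxy)undecyl]-5,6-dihydro-2H-pyran-2-one
Product: 17 (6R)-4-(diazoacetyl)-6-[(6S)-6-(tert-butyldimethylsilyloxy)undecyl]-5,6-dihydro-2H-pyran-2-one, via trifluoroacetyl diketone 16 (not isolated)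
Conditions: LiN(SiMe3)2, THF, −78 °C; CF3CO2CH2CF3; then 4-acetamidobenzenesulfonyl azide, Et3N, H2O (1 equiv), MeCN, rt
Reagents that add atoms: 4-acetamidobenzenesulfonyl azide, CC(=O)Nc1ccc(cc1)S(=O)(=O)N=[N+]=[N-]
Why: Detrifluoroacetylative diazo transfer, in which kinetic enolisation at the acetyl methyl (the only α-position of the ketone) and Claisen trifluoroacetylation activate that carbon for diazo transfer with loss of the trifluoroacetyl group; this avoids exposing the doubly activated ring alkene to diazomethane.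

Step 10
Reactants: 18 2-chloro-1,1-dimethoxyethane (chloroacetaldehyde dimethyl acetal)
Product: 20 methoxyethyne, via sodium methoxyacetylide 19 (not isolated)
Conditions: NaNH2 (3 equiv), liq. NH3, −33 °C; then sat. aq. NaCl, −20 °C; distil into a cold trap
Reagents that add atoms: none
Why: Twofold base-induced elimination (loss of HCl, then of methanol) gives the sodium acetylide, which is protonated on aqueous quench; the volatile ynol ether is distilled and used at once as a cold solution.

Step 11
Reactants: 17 (6R)-4-(diazoacetyl)-6-[(6S)-6-(tert-butyldimethylsilyloxy)undecyl]-5,6-dihydro-2H-pyran-2-one; 20 methoxyethyne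
Product: 25 (3R)-3-[(6S)-6-(tert-butyldimethylsilyloxy)undecyl]-8-hydroxy-6-methoxyisochroman-1-one, via vinylketene 21 (not isolated), via vinylcyclobutenone 22 (not isolated), via dienylketene 23 (not isolated), via cyclohexadienone 24 (not isolated)
Conditions: 20 (3 equiv), hν (254 nm, quartz), ClCH2CH2Cl, 5–10 °C; purge excess 20; then 80 °C
Reagents that add atoms: none
Why: Light expels N2 from 17 and ring carbon C4 migrates to the diazo carbon (Wolff rearrangement) to give vinylketene 21, whose electrophilic ketene carbon is attacked by the unsubstituted, nucleophilic carbon of the ynol ether in a [2+2] cycloaddition that gives the 3-methoxy-4-vinylcyclobutenone 22. On warming, strain-driven 4π electrocyclic opening gives dienylketene 23, and the benzene ring is closed by 6π electrocyclisation of the ketene carbon onto the lactone α-carbon (bond C8–C8a), after which 24 tautomerises irreversibly to the hydrogen-bonded phenol. The closest known reaction type is the Danheiser benzannulation in its photochemical form, in which α,β-unsaturated α′-diazo ketones and alkoxy- or silyloxyalkynes give resorcinol monoethers. No stereocentre is formed, and the existing centres at C3 and C6′ lie outside the reacting π-system and meet neither acid nor base. The selectivity needed is the orientation of the [2+2] step, which the polarity match between the ketene carbon and the ynol ether β-carbon should secure, placing the methoxy group at C6, meta to the C8 hydroxyl. The closure itself has only one possible terminus, because the vinylketene contains a single alkene whose far end is C8a.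

Step 12
Reactants: 25 (3R)-3-[(6S)-6-(tert-butyldimethylsilyloxy)undecyl]-8-hydroxy-6-methoxyisochroman-1-one
Product: 26 (3R)-8-hydroxy-3-[(6S)-6-hydroxyundecyl]-6-methoxyisochroman-1-one (target)
Conditions: HF·pyridine, pyridine, THF, 0 °C → rt
Reagents that add atoms: none
Why: Fluoride-driven cleavage of the silyl ether under buffered, weakly acidic conditions, which should leave the lactone, the phenol and both stereocentres untouched.

Compound list
1 | (S)-oct-1-yn-3-ol | CCCCC[C@H](O)C#C | starting material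
2 | (S)-tert-butyldimethyl(oct-1-yn-3-yloxy)silane | CCCCC[C@H](O[Si](C)(C)C(C)(C)C)C#C | intermediate
3 | 4-chloro-1,1-dimethoxybutane | COC(OC)CCCCl | starting material
4 | lithium acetylide of 2 | CCCCC[C@H](O[Si](C)(C)C(C)(C)C)C#C[Li] | intermediate (not isolated)
5 | (7S)-7-(tert-butyldimethylsilyloxy)-1,1-dimethoxydodec-5-yne | CCCCC[C@H](O[Si](C)(C)C(C)(C)C)C#CCCCC(OC)OC | intermediate
6 | (7S)-7-(tert-butyldimethylsilyloxy)-1,1-dimethoxydodecane | CCCCC[C@H](O[Si](C)(C)C(C)(C)C)CCCCCC(OC)OC | intermediate
7 | (7S)-7-(tert-butyldimethylsilyloxy)dodecanal | CCCCC[C@H](O[Si](C)(C)C(C)(C)C)CCCCCC=O | intermediate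
8 | 1-methoxy-1,3-bis(trimethylsilyloxy)buta-1,3-diene (Chan's diene) | C=C(O[Si](C)(C)C)C=C(OC)O[Si](C)(C)C | starting material
9 | methyl (5R,11S)-11-(tert-butyldimethylsilyloxy)-3,5-bis(trimethylsilyloxy)hexadec-2-enoate | CCCCC[C@H](O[Si](C)(C)C(C)(C)C)CCCCC[C@@H](O[Si](C)(C)C)CC(O[Si](C)(C)C)=CC(=O)OC | intermediate (not isolated)
10 | methyl (5R,11S)-11-(tert-butyldimethylsilyloxy)-5-hydroxy-3-oxohexadecanoate | CCCCC[C@H](O[Si](C)(C)C(C)(C)C)CCCCC[C@@H](O)CC(=O)CC(=O)OC | intermediate
11 | (6R)-6-[(6S)-6-(tert-butyldimethylsilyloxy)undecyl]oxane-2,4-dione | CCCCC[C@H](O[Si](C)(C)C(C)(C)C)CCCCC[C@@H]1CC(=O)CC(=O)O1 | intermediate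
12 | (6R)-6-[(6S)-6-(tert-butyldimethylsilyloxy)undecyl]-4-(trifluoromethanesulfonyloxy)-5,6-dihydro-2H-pyran-2-one | CCCCC[C@H](O[Si](C)(C)C(C)(C)C)CCCCC[C@@H]1CC(OS(=O)(=O)C(F)(F)F)=CC(=O)O1 | intermediate
13 | tributyl(1-ethoxyvinyl)stannane | CCCC[Sn](CCCC)(CCCC)C(=C)OCC | starting material
14 | (6R)-6-[(6S)-6-(tert-butyldimethylsilyloxy)undecyl]-4-(1-ethoxyvinyl)-5,6-dihydro-2H-pyran-2-one | CCCCC[C@H](O[Si](C)(C)C(C)(C)C)CCCCC[C@@H]1CC(C(=C)OCC)=CC(=O)O1 | intermediate (not isolated)
15 | (6R)-4-acetyl-6-[(6S)-6-(tert-butyldimethylsilyloxy)undecyl]-5,6-dihydro-2H-pyran-2-one | CCCCC[C@H](O[Si](C)(C)C(C)(C)C)CCCCC[C@@H]1CC(C(C)=O)=CC(=O)O1 | intermediate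
16 | (6R)-6-[(6S)-6-(tert-butyldimethylsilyloxy)undecyl]-4-(4,4,4-trifluoro-3-oxobutanoyl)-5,6-dihydro-2H-pyran-2-one | CCCCC[C@H](O[Si](C)(C)C(C)(C)C)CCCCC[C@@H]1CC(C(=O)CC(=O)C(F)(F)F)=CC(=O)O1 | intermediate (not isolated)
17 | (6R)-4-(diazoacetyl)-6-[(6S)-6-(tert-butyldimethylsilyloxy)undecyl]-5,6-dihydro-2H-pyran-2-one | CCCCC[C@H](O[Si](C)(C)C(C)(C)C)CCCCC[C@@H]1CC(C(=O)C=[N+]=[N-])=CC(=O)O1 | intermediate
18 | 2-chloro-1,1-dimethoxyethane | COC(OC)CCl | starting material
19 | sodium methoxyacetylide | [Na+].[C-]#COC | intermediate (not isolated)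
20 | methoxyethyne | COC#C | intermediate
21 | (6R)-6-[(6S)-6-(tert-butyldimethylsilyloxy)undecyl]-4-(2-oxoethenyl)-5,6-dihydro-2H-pyran-2-one | CCCCC[C@H](O[Si](C)(C)C(C)(C)C)CCCCC[C@@H]1CC(C=C=O)=CC(=O)O1 | intermediate (not isolated)
22 | (6R)-6-[(6S)-6-(tert-butyldimethylsilyloxy)undecyl]-4-(2-methoxy-4-oxocyclobut-2-en-1-yl)-5,6-dihydro-2H-pyran-2-one (either configuration at the cyclobutene carbon) | CCCCC[C@H](O[Si](C)(C)C(C)(C)C)CCCCC[C@@H]1CC(C2C(=O)C=C2OC)=CC(=O)O1 | intermediate (not isolated)
23 | (6R)-6-[(6S)-6-(tert-butyldimethylsilyloxy)undecyl]-4-(2-methoxy-4-oxobuta-1,3-dien-1-yl)-5,6-dihydro-2H-pyran-2-one | CCCCC[C@H](O[Si](C)(C)C(C)(C)C)CCCCC[C@@H]1CC(C=C(OC)C=C=O)=CC(=O)O1 | intermediate (not isolated)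
24 | (3R)-3-[(6S)-6-(tert-butyldimethylsilyloxy)undecyl]-6-methoxy-3,4-dihydro-1H-isochromene-1,8(8aH)-dione | CCCCC[C@H](O[Si](C)(C)C(C)(C)C)CCCCC[C@@H]1CC2=CC(OC)=CC(=O)C2C(=O)O1 | intermediate (not isolated)
25 | (3R)-3-[(6S)-6-(tert-butyldimethylsilyloxy)undecyl]-8-hydroxy-6-methoxyisochroman-1-one | CCCCC[C@H](O[Si](C)(C)C(C)(C)C)CCCCC[C@@H]1Cc2cc(OC)cc(O)c2C(=O)O1 | intermediate
26 | (3R)-8-hydroxy-3-[(6S)-6-hydroxyundecyl]-6-methoxyisochroman-1-one | CCCCC[C@H](O)CCCCC[C@@H]1Cc2cc(OC)cc(O)c2C(=O)O1 | target

Total step count: 12 (eleven on the main line and one for the alkyne).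
Longest linear sequence: 11 steps (steps 1–9, 11 and 12, from compound 1).

Steps most likely to fail

Step 11. The photogenerated ketene may be consumed before the [2+2] step, by dimerisation or by acylating phenol already formed. The enoate chromophore may also absorb and react on its own, or the 6π closure onto a carbonyl-bearing alkene terminus may be slow enough for the dienylketene to decompose. The fallback abandons the late ring construction and uses a preformed arene; it sets out from aldehyde 7 and returns at 25. Methylene transfer with dimethylsulfonium methylide (trimethylsulfonium iodide, n-BuLi, THF; Corey–Chaykovsky epoxidation) should give 2-[(6S)-6-(tert-butyldimethylsilyloxy)undecyl]oxirane F1 as both oxirane epimers. Hydrolytic kinetic resolution with the enantiomer of the (salen)Co(OAc) catalyst that hydrolyses the (2S)-epimer should leave (2R)-2-[(6S)-6-(tert-butyldimethylsilyloxy)undecyl]oxirane F2. Copper-catalysed opening at the CH2 terminus with 3,5-dimethoxyphenylmagnesium bromide (CuI, THF, −30 °C) should give (2R,8S)-8-(tert-butyldimethylsilyloxy)-1-(3,5-dimethoxyphenyl)tridecan-2-ol F3 with the carbinol centre retained. Bromination with NBS in MeCN, directed ortho to the side chain and para to a methoxy group, should give (2R,8S)-1-(2-bromo-3,5-dimethoxyphenyl)-8-(tert-butyldimethylsilyloxy)tridecan-2-ol F4. Bromine–lithium exchange on the alkoxide (n-BuLi, 2.2 equiv, −78 °C), carboxylation with CO2 and lactonisation on mildly acidic work-up should give (3R)-3-[(6S)-6-(tert-butyldimethylsilyloxy)undecyl]-6,8-dimethoxyisochroman-1-one F5. BCl3 in CH2Cl2 at −78 °C should then cleave only the C8 methyl ether, through chelation to the lactone carbonyl, to give 25; any material that also loses the silyl group is already 26.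

Step 9. The amide base may also remove a C5 proton (γ to the lactone carbonyl), which would open the ring by β-elimination of the carboxylate, or the enolate may add to unreacted ene-dione. The fallback replaces enolate chemistry by acylation of diazomethane; it sets out from triflate 12 and returns at 17. Palladium-catalysed hydroxycarbonylation (Pd(OAc)2, dppf, KOAc, CO 1 atm, DMSO, 60 °C) should give (6R)-6-[(6S)-6-(tert-butyldimethylsilyloxy)undecyl]-2-oxo-5,6-dihydro-2H-pyran-4-carboxylic acid F6. Oxalyl chloride with catalytic DMF in CH2Cl2 at 0 °C should give the acid chloride (6R)-6-[(6S)-6-(tert-butyldimethylsilyloxy)undecyl]-2-oxo-5,6-dihydro-2H-pyran-4-carbonyl chloride F7. Addition of F7 to cold ethereal diazomethane (−40 → 0 °C), quenched with acetic acid as soon as the chloride is consumed so that dipolar addition to the ring alkene cannot compete, should give 17.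

Step 5. Facial selectivity may be poor with an unbranched aldehyde, and because C11 is remote the (5S) epimer would be hard to remove; the configuration of 10 would be checked by ester derivatisation. The fallback sets the centre by ketone hydrogenation instead; it sets out from aldehyde 7 and returns at 11. Roskamp homologation (ethyl diazoacetate, SnCl2 cat., CH2Cl2) should give ethyl (9S)-9-(tert-butyldimethylsilyloxy)-3-oxotetradecanoate F8. Noyori hydrogenation with RuCl2[(R)-BINAP] (H2, EtOH, 50 °C) should give ethyl (3R,9S)-9-(tert-butyldimethylsilyloxy)-3-hydroxytetradecanoate F9. Claisen condensation with excess lithium enolate of tert-butyl acetate (LiN(iPr)2, THF, −78 → −20 °C) should give tert-butyl (5R,11S)-11-(tert-butyldimethylsilyloxy)-5-hydroxy-3-oxohexadecanoate F10. Heating F10 in toluene at 110 °C should expel tert-butanol and trap the acylketene with the δ-hydroxyl to give 11 under neutral conditions.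

Further compounds
F1 | step 11 | 2-[(6S)-6-(tert-butyldimethylsilyloxy)undecyl]oxirane (both oxirane epimers) | CCCCC[C@H](O[Si](C)(C)C(C)(C)C)CCCCCC1CO1
F2 | step 11 | (2R)-2-[(6S)-6-(tert-butyldimethylsilyloxy)undecyl]oxirane | CCCCC[C@H](O[Si](C)(C)C(C)(C)C)CCCCC[C@@H]1CO1
F3 | step 11 | (2R,8S)-8-(tert-butyldimethylsilyloxy)-1-(3,5-dimethoxyphenyl)tridecan-2-ol | CCCCC[C@H](O[Si](C)(C)C(C)(C)C)CCCCC[C@@H](O)Cc1cc(OC)cc(OC)c1
F4 | step 11 | (2R,8S)-1-(2-bromo-3,5-dimethoxyphenyl)-8-(tert-butyldimethylsilyloxy)tridecan-2-ol | CCCCC[C@H](O[Si](C)(C)C(C)(C)C)CCCCC[C@@H](O)Cc1cc(OC)cc(OC)c1Br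
F5 | step 11 | (3R)-3-[(6S)-6-(tert-butyldimethylsilyloxy)undecyl]-6,8-dimethoxyisochroman-1-one | CCCCC[C@H](O[Si](C)(C)C(C)(C)C)CCCCC[C@@H]1Cc2cc(OC)cc(OC)c2C(=O)O1
F6 | step 9 | (6R)-6-[(6S)-6-(tert-butyldimethylsilyloxy)undecyl]-2-oxo-5,6-dihydro-2H-pyran-4-carboxylic acid | CCCCC[C@H](O[Si](C)(C)C(C)(C)C)CCCCC[C@@H]1CC(C(=O)O)=CC(=O)O1
F7 | step 9 | (6R)-6-[(6S)-6-(tert-butyldimethylsilyloxy)undecyl]-2-oxo-5,6-dihydro-2H-pyran-4-carbonyl chloride | CCCCC[C@H](O[Si](C)(C)C(C)(C)C)CCCCC[C@@H]1CC(C(=O)Cl)=CC(=O)O1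
F8 | step 5 | ethyl (9S)-9-(tert-butyldimethylsilyloxy)-3-oxotetradecanoate | CCCCC[C@H](O[Si](C)(C)C(C)(C)C)CCCCCC(=O)CC(=O)OCC
F9 | step 5 | ethyl (3R,9S)-9-(tert-butyldimethylsilyloxy)-3-hydroxytetradecanoate | CCCCC[C@H](O[Si](C)(C)C(C)(C)C)CCCCC[C@@H](O)CC(=O)OCC
F10 | step 5 | tert-butyl (5R,11S)-11-(tert-butyldimethylsilyloxy)-5-hydroxy-3-oxohexadecanoate | CCCCC[C@H](O[Si](C)(C)C(C)(C)C)CCCCC[C@@H](O)CC(=O)CC(=O)OC(C)(C)C
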